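The reading time of 8.0 min was the one point at which I had to know how much product stood in grey, red and green.

| flask | substrate | solid reagent | temperature | remark | time |
|---|---|---|---|---|---|
| summer | 0.23 M | 0.28 M | 65 °C | run made earlier |  |
| noon | 0.52 M | 0.28 M | 85 °C | run made earlier |  |
| grey | 0.35 M | 0.280 M | 100 °C |  | 8.0 min |
| red | 0.35 M | 0.280 M | 85 °C |  | 8.0 min |
| green | 0.35 M | 0.280 M | 70 °C |  | 8.0 min |

| run | time / min | product / % |
|---|---|---|
| summer | 4.00 | 42.6 |
| summer | 8.00 | 72.0 |
| summer | 15.0 | 79.6 |
| summer | 30.0 | 86.9 |
| noon | 1.33 | 6.3 |
| noon | 3.00 | 14.1 |
| noon | 6.00 | 28.0 |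
| noon | 10.0 | 46.3 |

(each reading ± 0.5 percentage points)

- solid reagent is a solid; its amount is given per volume of the solution
- the earlier runs were read with a standard deviation of 0.5 percentage points
- at the start none of the solid reagent is in solution
- a reading or a percentage of product counts all its forms, free or not

1. the flask that comes out highest in amount of product, in percent of the substrate charged, or "all alike" when all lie within 1.5 percentage points (grey / red / green / all alike)
2. product at the end, in percent of the substrate charged, grey
3. product at the end, in percent of the substrate charged, red
4. product at the end, in percent of the substrate charged, green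

The summer run made 0.0245 M/min of product over its opening 4.00 min, and the noon run made 0.0241 M/min over 10.0 min, about the same rate in both. Yet noon held 2.26 times the substrate and stood at 85 °C against 65 °C. With equal solid reagent in both, I read dissolution as the rate-limiting step. I took the mean, 0.0243 M/min, as the feed, the molar rate of product formation while the line stays straight. This zero-order rate integrates to c_product = feed × t.

Red looked nearly the same as the noon run, with equal temperature and solid reagent but less substrate. At 8.0 min the line gives both 0.194 M, but the divisors differ, so noon's line stands at 37.4 % and red's at 55.5 %.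

Would red stay on the line? The summer run fell off it, reading 72.0 % at 8.00 min against a line value of 84.5 %. But it was still on the line at 4.00 min, with 0.132 M unconverted. By the line, red holds 0.156 M unconverted at 8.0 min, more than that. By the line, the solid reagent also outlasts the reading, since charge over feed is 11.5 min, longer than 8.0 min. Grey, at 100 °C, lay beyond both runs. I therefore committed to 55.5 % in each flask.

The forecast gave 55.7 %, 55.7 % and 55.5 % for grey, red and green, so all alike, slightly above my figure for grey and red, on the grounds that “It looks limited by dissolution of the solid”.

The flasks came out all alike: grey 55.9 %, red 55.8 %, green 55.8 %.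

    substrate ⇌ reactive form (K = 1.60, k = 0.0110 /s, Ea = 99.0 kJ/mol, ΔH = −60.0 kJ/mol)
    partner + reactive form → product (k = 78.0 /M/s, Ea = 58.0 kJ/mol)
    partner + product ⇌ idle adduct, settled at all times (K = 3.00 /M, ΔH = 14.0 kJ/mol)
    substrate ⇌ dormant form (K = 2.90, k = 0.00360 /s, Ea = 104 kJ/mol, ΔH = 6.00 kJ/mol)
    solid reagent ⇌ partner, rate k5*(cs5 - [partner]) while solid is left; crystals form when [partner] > cs5 (solubility = 0.240 M, k = 0.00170 /s)
    (constants at 70 °C)

Red held 30.1 % of its solid reagent at 8.00 min, where the feed reckons 30.6 %. A neighbour of red charged with 0.11 M of solid reagent makes that the limiting reagent: the feed consumes it in 4.53 min, sooner than 8.0 min, and its charge allows product of 31.4 % of the substrate. That neighbour gave 31.4 %, with 0 % of its solid reagent left.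

(Readings and results are simulated on assumed constants; noise was put on by code.)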